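**Plan**

1. Numbering (labdane type): ring A = C1–C5 + C10, ring B = C5–C10. C4 carries CH3 and the 4-methylpent-3-enyl chain, C10 and C8 each carry a CH3, and C9 carries the acid chain C11–C15.
2. Cuts, last to first: C13=C14 (Horner–Wadsworth–Emmons); C9–C11 (enol triflate cross-coupling); the CH=CMe2 alkene of the C4 chain (Wittig); then, in one radical event, C3–C4 (closing ring A) together with the bond between the first and second CH2 of the C4 chain; finally C10–C1 and C10–CH3 (enolate alkylations).
3. Enabling feature: ring B with C8–CH3, an oxidised C9, C5–C4, the C4 methyl and the first chain CH2 is the p-menthane skeleton of (R)-carvone, whose isopropenyl group is C4(=CH2)CH3. A carbon radical adding to that =CH2 starts the C4 chain and makes C4 a tertiary radical, placed to reach a C3 acceptor carried by C10.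
4. Forward order: ring B is bought as carvone; C10 is methylated, then allylated with a 2-sulfonylallyl bromide; radical addition/cyclisation closes ring A; enone → enol triflate → B-alkyl coupling joins the C9 chain; the sulfone is removed; ester → CH=CMe2; ketal → ketone → (E)-enoic acid.
5. Stereochemistry: C5 comes from (R)-carvone; C10 from alkylation anti to the isopropenyl group (CH3 first, chain second), which also fixes the trans ring fusion; C4 from the ring closure (CH3 axial, chain equatorial); 13E from the olefination.

Key step: step 5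

Remark: bromide 3 is made in two steps because its commercial supply is uncertain; all other reagents are taken as commercial. Atom numbers in the text follow the labdane numbering defined above.

**Route**

Step 1
Reactants: 1 phenyl vinyl sulfone
Product: 2 2-(phenylsulfonyl)prop-2-en-1-ol
Conditions: aq. formaldehyde (37 %), DABCO (cat.), THF, rt
Reagents that add atoms: formaldehyde (C=O)
Why: Morita–Baylis–Hillman reaction, in which DABCO adds to the vinyl sulfone and the resulting α-sulfonyl carbanion is hydroxymethylated before the amine leaves.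

Step 2
Reactants: 2 2-(phenylsulfonyl)prop-2-en-1-ol
Product: 3 3-bromo-2-(phenylsulfonyl)prop-1-ene
Conditions: PBr3 (0.4 equiv), Et2O, 0 °C
Reagents that add atoms: phosphorus tribromide (BrP(Br)Br)
Why: standard conversion of a primary allylic alcohol into the bromide, and because the allyl unit is symmetrical direct and allylic displacement give the same product.

Step 3
Reactants: 4 (R)-(–)-carvone
Product: 6 6-methylcarvone (both C6 epimers), via lithium dienolate 5 (not isolated)
Conditions: LiN(i-Pr)2 (commercial solution), THF, –78 °C; MeI, –78 to 0 °C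
Reagents that add atoms: iodomethane (CI)
Why: kinetic α′-deprotonation gives the cross-conjugated enolate, which is C-methylated (enolate alkylation); the new centre need not be controlled because it is enolised again in step 4.

Step 4
Reactants: 6 6-methylcarvone; 3 3-bromo-2-(phenylsulfonyl)prop-1-ene
Product: 8 (5S,6S)-6-methyl-6-[2-(phenylsulfonyl)allyl]carvone, via lithium enolate 7 (not isolated)
Conditions: LiN(i-Pr)2, THF, –78 °C; then 3, –78 °C
Reagents that add atoms: none
Why: enolate allylation by addition–elimination on the bromomethyl vinyl sulfone, with the electrophile entering anti to the neighbouring isopropenyl group, so that C10 receives the chain trans and the methyl cis to the C5 substituent.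

Step 5
Reactants: 8 (5S,6S)-6-methyl-6-[2-(phenylsulfonyl)allyl]carvone
Product: 9 bicyclic enone ester sulfone (C2 epimers)
Conditions: methyl bromoacetate (3 equiv), fac-Ir(ppy)3 (1 mol %), Hantzsch ester (1.5 equiv, added in portions), NaHCO3, MeCN, blue LEDs, rt
Reagents that add atoms: methyl bromoacetate (COC(=O)CBr)
Why: The photoexcited iridium complex reduces the bromoacetate to the electrophilic radical •CH2CO2Me, which adds to the terminal CH2 of the electron-rich isopropenyl group; the nucleophilic tertiary C4 radical so formed adds to C3, the CH2 terminus of the vinyl sulfone, and the α-sulfonyl radical at C2 is quenched by hydrogen transfer from the Hantzsch ester. The closest known reaction type is the radical addition–cyclisation (Giese) cascade of α-halo esters with dienes under photoredox or tin hydride conditions. Ring A closes in the 6-endo-trig mode, because exo attack would have to hit the fully substituted, sulfonyl-bearing C2 and would leave an unstabilised primary radical. At the new stereocentre C4, the substituent that ends axial in the chair-like transition state lies anti to H5, gauche to C6 and to the quaternary C10 and syn to the axial C10 methyl, so the small CH3 should take this place and the CH2CH2CO2Me chain the equatorial one; C2 forms as a mixture and is removed in step 8, and the trans ring fusion follows from the trans arrangement of the C10 chain and the C5 substituent fixed in step 4. The step needs polarity matching, secured by the substrate having one electron-rich alkene (isopropenyl) for the electrophilic radical and only electron-poor ones (vinyl sulfone, enone) for the tertiary radical, of which the enone is out of reach. It also needs ring closure to outrun hydrogen transfer, helped by a hydridic donor that reacts sluggishly with nucleophilic alkyl radicals and is kept at low concentration.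

Step 6
Reactants: 9 bicyclic enone ester sulfone
Product: 11 enol triflate, via lithium enolate 10 (not isolated)
Conditions: LiBH(s-Bu)3 (1.1 equiv), THF, –78 °C; then N-(5-chloro-2-pyridyl)bis(trifluoromethanesulfonimide), –78 °C to rt
Reagents that add atoms: N-(5-chloropyridin-2-yl)-1,1,1-trifluoro-N-(trifluoromethylsulfonyl)methanesulfonamide (O=S(=O)(N(c1ccc(Cl)cn1)S(=O)(=O)C(F)(F)F)C(F)(F)F)
Why: conjugate hydride reduction of the enone, whose β-carbon C7 carries only hydrogen besides the ring bond (the C9 carbonyl next to quaternary C10 is too hindered for direct attack), gives the C8=C9 enolate regiospecifically, and O-sulfonylation traps it as the triflate while ester and sulfone stay untouched at –78 °C.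

Step 7
Reactants: 11 enol triflate
Product: 12 ketal ester sulfone
Conditions: 2-methyl-2-vinyl-1,3-dioxolane, 9-BBN, THF, rt; then 11, PdCl2(dppf), AsPh3, Cs2CO3, DMF–H2O, 60 °C
Reagents that add atoms: 2-methyl-2-vinyl-1,3-dioxolane (C=CC1(C)OCCO1)
Why: B-alkyl Suzuki–Miyaura coupling, in which anti-Markovnikov hydroboration gives a primary alkylborane that couples with the enol triflate, fixing the tetrasubstituted C8=C9 alkene and bringing in C11–C13 and the C13 methyl as a masked methyl ketone.

Step 8
Reactants: 12 ketal ester sulfone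
Product: 13 ketal ester
Conditions: Mg turnings, MeOH, 50 °C
Reagents that add atoms: none
Why: reductive desulfonylation by electron transfer removes the C2 helper group from both epimers, and the methyl ester, the ketal and the tetrasubstituted alkene are inert to magnesium in methanol.

Step 9
Reactants: 13 ketal ester
Product: 14 ketal aldehyde
Conditions: i-Bu2AlH (1.05 equiv), CH2Cl2, –78 °C; aq. potassium sodium tartrate work-up
Reagents that add atoms: none
Why: partial reduction of the only carbonyl group present, the methyl ester, stops at the aldehyde because the tetrahedral aluminium hemiacetal is stable at –78 °C.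

Step 10
Reactants: 14 ketal aldehyde
Product: 15 ketal triene
Conditions: i-PrPPh3I, n-BuLi, THF, 0 °C; then 14, –78 °C to rt
Reagents that add atoms: isopropyltriphenylphosphonium iodide (CC(C)[P+](c1ccccc1)(c1ccccc1)c1ccccc1.[I-])
Why: Wittig olefination with isopropylidenetriphenylphosphorane completes the 4-methylpent-3-enyl chain, with no alkene geometry to control.

Step 11
Reactants: 15 ketal triene
Product: 16 methyl ketone
Conditions: PPTS, acetone–H2O, 50 °C
Reagents that add atoms: water (O)
Why: mild acid-catalysed ketal hydrolysis frees the methyl ketone without touching the tri- and tetrasubstituted alkenes.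

Step 12
Reactants: 16 methyl ketone
Product: 17 (E)-ethyl ester
Conditions: (EtO)2P(O)CH2CO2Et, NaH, THF, 0 °C to reflux
Reagents that add atoms: triethyl phosphonoacetate (CCOC(=O)CP(=O)(OCC)OCC)
Why: Horner–Wadsworth–Emmons olefination of the methyl ketone should favour the E alkene, with the ester trans to the larger CH2CH2 branch; the minor Z isomer is to be removed by chromatography.

Step 13
Reactants: 17 (E)-ethyl ester
Product: 19 target acid, via lithium carboxylate 18 (not isolated)
Conditions: LiOH, THF–MeOH–H2O, 50 °C; then 1 M HCl to pH 3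
Reagents that add atoms: lithium hydroxide ([Li+].[OH-])
Why: ester saponification followed by acidification gives the acid, and no stereocentre or alkene geometry is at risk under these conditions.

**Compound list**

1 | phenyl vinyl sulfone | C=CS(=O)(=O)c1ccccc1 | starting material
2 | 2-(phenylsulfonyl)prop-2-en-1-ol | C=C(CO)S(=O)(=O)c1ccccc1 | intermediate
3 | 3-bromo-2-(phenylsulfonyl)prop-1-ene | C=C(CBr)S(=O)(=O)c1ccccc1 | intermediate
4 | (R)-(–)-carvone, (5R)-2-methyl-5-(prop-1-en-2-yl)cyclohex-2-en-1-one | C=C(C)[C@@H]1CC=C(C)C(=O)C1 | starting material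
5 | lithium cross-conjugated dienolate of 4 (O–Li on the former carbonyl carbon, new C1=C6 double bond, C5 as in 4) | C=C(C)[C@@H]1CC=C(C)C(O[Li])=C1 | intermediate
6 | (5R)-2,6-dimethyl-5-(prop-1-en-2-yl)cyclohex-2-en-1-one (6-methylcarvone, both C6 epimers) | C=C(C)[C@@H]1CC=C(C)C(=O)C1C | intermediate
7 | lithium cross-conjugated dienolate of 6 (O–Li on the former carbonyl carbon, C1=C6 double bond bearing the new methyl, C5 as in 4) | C=C(C)[C@@H]1CC=C(C)C(O[Li])=C1C | intermediate
8 | (5S,6S)-2,6-dimethyl-6-[2-(phenylsulfonyl)prop-2-en-1-yl]-5-(prop-1-en-2-yl)cyclohex-2-en-1-one (sulfonylallyl chain trans, methyl cis to the isopropenyl group) | C=C(C)[C@@H]1CC=C(C)C(=O)[C@@]1(C)CC(=C)S(=O)(=O)c1ccccc1 | intermediate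
9 | methyl 3-[(1R,4aS,8aS)-1,4a,6-trimethyl-5-oxo-3-(phenylsulfonyl)-1,2,3,4,4a,5,8,8a-octahydronaphthalen-1-yl]propanoate (trans-fused; C4 methyl axial, cis to the angular methyl; both epimers at the sulfonyl carbon) | COC(=O)CC[C@]1(C)CC(S(=O)(=O)c3ccccc3)C[C@]2(C)C(=O)C(C)=CC[C@@H]12 | intermediate
10 | lithium enolate from conjugate reduction of 9 (O–Li on C9, C8=C9 double bond, C7 now CH2, other centres as in 9) | COC(=O)CC[C@]1(C)CC(S(=O)(=O)c3ccccc3)C[C@]2(C)C(O[Li])=C(C)CC[C@@H]12 | intermediate
11 | methyl 3-[(1R,4aS,8aS)-1,4a,6-trimethyl-3-(phenylsulfonyl)-5-{[(trifluoromethyl)sulfonyl]oxy}-1,2,3,4,4a,7,8,8a-octahydronaphthalen-1-yl]propanoate (sulfonyl carbon epimers) | COC(=O)CC[C@]1(C)CC(S(=O)(=O)c3ccccc3)C[C@]2(C)C(OS(=O)(=O)C(F)(F)F)=C(C)CC[C@@H]12 | intermediate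
12 | methyl 3-[(1R,4aS,8aS)-1,4a,6-trimethyl-5-[2-(2-methyl-1,3-dioxolan-2-yl)ethyl]-3-(phenylsulfonyl)-1,2,3,4,4a,7,8,8a-octahydronaphthalen-1-yl]propanoate (sulfonyl carbon epimers) | COC(=O)CC[C@]1(C)CC(S(=O)(=O)c3ccccc3)C[C@]2(C)C(CCC3(C)OCCO3)=C(C)CC[C@@H]12 | intermediate
13 | methyl 3-[(1S,4aS,8aS)-1,4a,6-trimethyl-5-[2-(2-methyl-1,3-dioxolan-2-yl)ethyl]-1,2,3,4,4a,7,8,8a-octahydronaphthalen-1-yl]propanoate | COC(=O)CC[C@]1(C)CCC[C@]2(C)C(CCC3(C)OCCO3)=C(C)CC[C@@H]12 | intermediate
14 | 3-[(1S,4aS,8aS)-1,4a,6-trimethyl-5-[2-(2-methyl-1,3-dioxolan-2-yl)ethyl]-1,2,3,4,4a,7,8,8a-octahydronaphthalen-1-yl]propanal | O=CCC[C@]1(C)CCC[C@]2(C)C(CCC3(C)OCCO3)=C(C)CC[C@@H]12 | intermediate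
15 | 2-methyl-2-{2-[(4aS,5S,8aS)-2,5,8a-trimethyl-5-(4-methylpent-3-en-1-yl)-3,4,4a,5,6,7,8,8a-octahydronaphthalen-1-yl]ethyl}-1,3-dioxolane | CC(C)=CCC[C@]1(C)CCC[C@]2(C)C(CCC3(C)OCCO3)=C(C)CC[C@@H]12 | intermediate
16 | 4-[(4aS,5S,8aS)-2,5,8a-trimethyl-5-(4-methylpent-3-en-1-yl)-3,4,4a,5,6,7,8,8a-octahydronaphthalen-1-yl]butan-2-one | CC(C)=CCC[C@]1(C)CCC[C@]2(C)C(CCC(C)=O)=C(C)CC[C@@H]12 | intermediate
17 | ethyl (2E)-3-methyl-5-[(4aS,5S,8aS)-2,5,8a-trimethyl-5-(4-methylpent-3-en-1-yl)-3,4,4a,5,6,7,8,8a-octahydronaphthalen-1-yl]pent-2-enoate | CC(C)=CCC[C@]1(C)CCC[C@]2(C)C(CC/C(C)=C/C(=O)OCC)=C(C)CC[C@@H]12 | intermediate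
18 | lithium (2E)-3-methyl-5-[(4aS,5S,8aS)-2,5,8a-trimethyl-5-(4-methylpent-3-en-1-yl)-3,4,4a,5,6,7,8,8a-octahydronaphthalen-1-yl]pent-2-enoate | CC(C)=CCC[C@]1(C)CCC[C@]2(C)C(CC/C(C)=C/C(=O)[O-])=C(C)CC[C@@H]12.[Li+] | intermediate
19 | (2E)-3-methyl-5-[(4aS,5S,8aS)-2,5,8a-trimethyl-5-(4-methylpent-3-en-1-yl)-3,4,4a,5,6,7,8,8a-octahydronaphthalen-1-yl]pent-2-enoic acid (CNP0237483.2) | CC(C)=CCC[C@]1(C)CCC[C@]2(C)C(CC/C(C)=C/C(=O)O)=C(C)CC[C@@H]12 | target

**Step count**

Total: 13 steps. Longest linear sequence: 12 steps (steps 1, 2 and 4–13, counted from phenyl vinyl sulfone 1 through bromide 3 to the target); the methylation of (R)-carvone (step 3) is the side branch and joins at step 4.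

**Steps most likely to fail**

1. Step 5. The acetate radical or the tertiary C4 radical may be quenched by hydrogen transfer before the next C–C bond forms, and the preference for the equatorial chain at C4 may be incomplete. The fallback sets out from 8 and comes back at 9, and it takes the bimolecular radical step out of the sequence. Allylic hydroxylation of the isopropenyl methyl of 8 (SeO2 cat., t-BuOOH, CH2Cl2, rt) should give the allylic alcohol F1. A Johnson–Claisen rearrangement (MeC(OMe)3, cat. EtCO2H, 130 °C) then moves the alkene and delivers the γ,δ-unsaturated methyl ester F2, which holds a 1,1-disubstituted alkene at C4 and the complete ester chain. A hydrogen-atom-transfer-initiated Giese cyclisation (Fe(acac)3, PhSiH3, EtOH, 0 °C to rt) forms the same tertiary C4 radical inside the molecule and closes ring A onto the vinyl sulfone to give 9. Because this ring closure is unimolecular it can be run cold, which should sharpen the face preference at C4.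

2. Step 7. Transmetalation of the alkylborane onto the congested alkenylpalladium species (flanked by quaternary C10 and the C8 methyl) may be slow, so that protodeboronation, β-hydride elimination or triflate hydrolysis take over. The fallback sets out from 11 and comes back at 12, and it builds the C9–C11 bond by alkene insertion instead. A Heck reaction of 11 with methyl vinyl ketone (Pd(OAc)2, PPh3, Et3N, DMF, 70 °C) should give the (E)-dienone F3. Conjugate reduction of its unhindered disubstituted enone double bond with [(Ph3P)CuH]6 (benzene, rt) gives the methyl ketone F4, the tetrasubstituted C8=C9 alkene being too hindered to react. Ketalisation (ethylene glycol, PPTS, benzene, reflux with water removal) then gives 12.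

3. Step 4. The lithium enolate may add to the vinyl sulfone of product already formed (oligomerisation), O-allylation may compete, and the anti selectivity may erode with so reactive an electrophile. The fallback sets out from 6 and comes back at 8, and it installs the sulfone after the C–C bond. Alkylation of the enolate of 6 with 2,3-dibromopropene (LiN(i-Pr)2, THF, –78 to 0 °C) should give the vinyl bromide F5, which is no Michael acceptor. Copper-catalysed sulfonylation (PhSO2Na, CuI, N,N′-dimethylethylenediamine, DMSO, 100 °C) then converts the vinyl bromide into the vinyl sulfone 8.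

**Further compounds**

F1 | step 5 | (5S,6S)-5-(3-hydroxyprop-1-en-2-yl)-2,6-dimethyl-6-[2-(phenylsulfonyl)prop-2-en-1-yl]cyclohex-2-en-1-one | C=C(CO)[C@@H]1CC=C(C)C(=O)[C@@]1(C)CC(=C)S(=O)(=O)c1ccccc1
F2 | step 5 | methyl 4-{(1S,2S)-2,4-dimethyl-3-oxo-2-[2-(phenylsulfonyl)prop-2-en-1-yl]cyclohex-4-en-1-yl}pent-4-enoate | COC(=O)CCC(=C)[C@@H]1CC=C(C)C(=O)[C@@]1(C)CC(=C)S(=O)(=O)c1ccccc1
F3 | step 7 | methyl 3-[(1R,4aS,8aS)-1,4a,6-trimethyl-5-[(1E)-3-oxobut-1-en-1-yl]-3-(phenylsulfonyl)-1,2,3,4,4a,7,8,8a-octahydronaphthalen-1-yl]propanoate (sulfonyl carbon epimers) | COC(=O)CC[C@]1(C)CC(S(=O)(=O)c3ccccc3)C[C@]2(C)C(/C=C/C(C)=O)=C(C)CC[C@@H]12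
F4 | step 7 | methyl 3-[(1R,4aS,8aS)-1,4a,6-trimethyl-5-(3-oxobutyl)-3-(phenylsulfonyl)-1,2,3,4,4a,7,8,8a-octahydronaphthalen-1-yl]propanoate (sulfonyl carbon epimers) | COC(=O)CC[C@]1(C)CC(S(=O)(=O)c3ccccc3)C[C@]2(C)C(CCC(C)=O)=C(C)CC[C@@H]12
F5 | step 4 | (5S,6S)-6-(2-bromoprop-2-en-1-yl)-2,6-dimethyl-5-(prop-1-en-2-yl)cyclohex-2-en-1-one | C=C(C)[C@@H]1CC=C(C)C(=O)[C@@]1(C)CC(Br)=C
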